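**Assumption:** all five starting materials (1, 2, 5, 10, 11) are taken as catalogue chemicals. Locants used: coumaran C2/C3 and side chain C7' (carbinol), C8', C9'; the target is (2S,3R,7'S,8'R). The route is a paper proposal; nothing here has been run.

## Retrosynthetic overview

1. Target 17 ⇐ one global LiBH4 reduction of the bis-imide aryl pivalate 16, which unmasks both CH2OH groups and the ring-Y phenol.
2. 16 ⇐ oxidative 8–5 (β-5) radical cross-coupling of the pre-formed β-1 unit 9 (free ring-X phenol) with feruloyl sultam 14, then quinone-methide closure. The dihydrobenzofuran is the only ring made and it is made last.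
3. 9 ⇐ Evans syn-aldol of arylacetyl imide 4 with vanillin (sets C7'/C8').
4. 4 ⇐ homovanillic acid + (S)-4-benzyloxazolidin-2-one; 14 ⇐ O-acetylferulic acid + (1R)-(+)-camphorsultam.

## Route

**Step 1**
Reactants: 1 homovanillic acid; 2 (S)-4-benzyloxazolidin-2-one
Product: 4 (S)-4-benzyl-3-{[3-methoxy-4-(pivaloyloxy)phenyl]acetyl}oxazolidin-2-one, via mixed pivalic anhydride 3 (not isolated)
Conditions: PivCl (2.3 equiv), Et3N (3.5 equiv), THF, −20 → 0 °C; then 2, LiCl, rt
Reagents that add atoms: pivaloyl chloride, CC(C)(C)C(Cl)=O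
Why: Mixed-anhydride N-acylation of the oxazolidinone (PivCl/Et3N/LiCl protocol), in which the second equivalent of PivCl caps the phenol as a hindered aryl pivalate that survives until the final hydride step; no stereocentre is formed.

**Step 2**
Reactants: 4 arylacetyl imide; 5 vanillin
Product: 9 (S)-4-benzyl-3-[(2S,3S)-3-hydroxy-3-(4-hydroxy-3-methoxyphenyl)-2-(3-methoxy-4-pivaloyloxyphenyl)propanoyl]oxazolidin-2-one, via O-TMS-vanillin 6 (not isolated), via Z-dibutylboron enolate 7 (not isolated), via boron aldolate 8 (not isolated)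
Conditions: 5, HMDS (0.6 equiv), cat. TMSCl, 60 °C, then vacuum; 4, Bu2BOTf, iPr2NEt, CH2Cl2, 0 °C; add 6, −78 → 0 °C; pH 7 buffer, MeOH, 30% H2O2, 0 °C
Reagents that add atoms: none
Why: Evans boron syn-aldol in which the Z-enolate reacts through a Zimmerman–Traxler chair on the face anti to the benzyl group, giving the 2S,3S "Evans syn" imide (the 8'R,7'S geometry of the target once C9' is reduced), while the transient aryl TMS ether keeps the phenol off boron and is lost in the methanolic work-up.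

**Step 3**
Reactants: 10 (E)-4-acetoxy-3-methoxycinnamic acid; 11 (2S)-bornane-10,2-sultam [(1R)-(+)-2,10-camphorsultam]
Product: 14 N-[(E)-feruloyl]-(2S)-bornane-10,2-sultam, via acid chloride 12 (not isolated), via O-acetyl feruloyl sultam 13 (not isolated)
Conditions: 10, (COCl)2, cat. DMF, CH2Cl2, rt; 11, NaH, toluene, 0 °C, added to 12, rt; then pyrrolidine (3 equiv), rt, 20 min
Reagents that add atoms: none
Why: N-acylation of the sultam sodium salt by the acid chloride followed by chemoselective aminolysis of the aryl acetate (aryl ester far more reactive than the N-acyl sultam); the E-alkene is retained and no stereocentre is formed.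

**Step 4**
Reactants: 9 phenolic β-1 imide; 14 feruloyl sultam
Product: 16 trans-coumaran bis-imide (coumaran 2S,3S and side chain 2S,3S by CIP; same geometry as the target), via p-quinone methide 15 (not isolated)
Conditions: Ag2O (1.5 equiv), CH2Cl2, rt, dark; 14 (1.4 equiv) added by syringe pump over 8 h; chromatography
Reagents that add atoms: none
Why: Proposed new method: Ag(I) oxidises both guaiacyl phenols to phenoxyl radicals, and the feruloyl radical (spin at C8, kept dilute by slow addition so that it meets the ring-X radical rather than itself) bonds through C8 to the free ortho carbon C5 of 9 on the C8 face left open by the (2S)-sultam in its s-cis, C=O/SO2-anti conformer (the sense inferred from thermal additions to N-enoyl sultams, setting C3); the dienone then re-aromatises and the phenol closes 5-exo onto quinone methide 15 to give the 2,3-trans ring (setting C2). The closest known reactions are the Ag2O 8–5 dehydrodimerisation of feruloyl camphorsultam and the cross-coupling of monolignol radicals with 4-alkylguaiacol end groups; the minor coumaran isomer is a diastereomer and is removed here together with 8–O–4 and homodimer by-products.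

**Step 5**
Reactants: 16 coumaran bis-imide
Product: 17 target, (2S,3R)-coumaran with (7'S,8'R) side chain
Conditions: LiBH4 (10 equiv), THF, H2O (2 equiv), 0 °C → rt; aq NH4Cl
Reagents that add atoms: none
Why: Reductive cleavage of both N-acyl auxiliaries at the exocyclic carbonyl (LiBH4 imide reduction to primary alcohols) and of the aryl pivalate in one operation; hydride delivery outpaces enolisation, so C3 and C8' are not epimerised and no stereocentre is touched.

## Compound list

1 | homovanillic acid | COc1cc(CC(=O)O)ccc1O | starting material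
2 | (S)-4-benzyloxazolidin-2-one | O=C1OC[C@H](Cc2ccccc2)N1 | starting material
3 | [3-methoxy-4-(pivaloyloxy)phenyl]acetic pivalic anhydride | COc1cc(CC(=O)OC(=O)C(C)(C)C)ccc1OC(=O)C(C)(C)C | intermediate (not isolated)
4 | (S)-4-benzyl-3-{[3-methoxy-4-(pivaloyloxy)phenyl]acetyl}oxazolidin-2-one | COc1cc(CC(=O)N2[C@@H](Cc3ccccc3)COC2=O)ccc1OC(=O)C(C)(C)C | intermediate
5 | vanillin | COc1cc(C=O)ccc1O | starting material
6 | 3-methoxy-4-(trimethylsilyloxy)benzaldehyde | COc1cc(C=O)ccc1O[Si](C)(C)C | intermediate (not isolated)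
7 | (Z)-dibutylboron enolate of 4 | CCCCB(CCCC)O/C(=C\c1ccc(OC(=O)C(C)(C)C)c(OC)c1)N1[C@@H](Cc2ccccc2)COC1=O | intermediate (not isolated)
8 | dibutylboron aldolate, aryl O-TMS | COc1cc([C@@H](OB(CCCC)CCCC)[C@@H](C(=O)N2[C@@H](Cc3ccccc3)COC2=O)c2ccc(OC(=O)C(C)(C)C)c(OC)c2)ccc1O[Si](C)(C)C | intermediate (not isolated)
9 | (S)-4-benzyl-3-[(2S,3S)-3-hydroxy-3-(4-hydroxy-3-methoxyphenyl)-2-(3-methoxy-4-pivaloyloxyphenyl)propanoyl]oxazolidin-2-one | COc1cc([C@@H](O)[C@@H](C(=O)N2[C@@H](Cc3ccccc3)COC2=O)c2ccc(OC(=O)C(C)(C)C)c(OC)c2)ccc1O | intermediate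
10 | (E)-4-acetoxy-3-methoxycinnamic acid | COc1cc(/C=C/C(=O)O)ccc1OC(C)=O | starting material
11 | (2S)-bornane-10,2-sultam, (1R)-(+)-2,10-camphorsultam | CC1(C)[C@H]2CC[C@@]13CS(=O)(=O)N[C@H]3C2 | starting material
12 | (E)-4-acetoxy-3-methoxycinnamoyl chloride | COc1cc(/C=C/C(Cl)=O)ccc1OC(C)=O | intermediate (not isolated)
13 | N-[(E)-4-acetoxy-3-methoxycinnamoyl]-(2S)-bornane-10,2-sultam | COc1cc(/C=C/C(=O)N2[C@H]3C[C@@H]4CC[C@@]3(CS2(=O)=O)C4(C)C)ccc1OC(C)=O | intermediate (not isolated)
14 | N-[(E)-feruloyl]-(2S)-bornane-10,2-sultam | COc1cc(/C=C/C(=O)N2[C@H]3C[C@@H]4CC[C@@]3(CS2(=O)=O)C4(C)C)ccc1O | intermediate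
15 | p-quinone methide of the 8–5 adduct (ring X re-aromatised) | COC1=CC(=C[C@@H](C(=O)N2[C@H]3C[C@@H]4CC[C@@]3(CS2(=O)=O)C4(C)C)c2cc([C@@H](O)[C@@H](C(=O)N3[C@@H](Cc4ccccc4)COC3=O)c3ccc(OC(=O)C(C)(C)C)c(OC)c3)cc(OC)c2O)C=CC1=O | intermediate (not isolated)
16 | trans-2-(4-hydroxy-3-methoxyphenyl)-7-methoxy-2,3-dihydrobenzofuran carrying the 3-carbonyl sultam and the 5-[(1S,2S)-1-hydroxy-2-(3-methoxy-4-pivaloyloxyphenyl)-3-oxo-3-(oxazolidinonyl)propyl] group | COc1cc([C@H]2Oc3c(OC)cc([C@@H](O)[C@@H](C(=O)N4[C@@H](Cc5ccccc5)COC4=O)c4ccc(OC(=O)C(C)(C)C)c(OC)c4)cc3[C@@H]2C(=O)N2[C@H]3C[C@@H]4CC[C@@]3(CS2(=O)=O)C4(C)C)ccc1O | intermediate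
17 | CNP0294468.1, (1S,2R)-1-[(2S,3R)-2-(4-hydroxy-3-methoxyphenyl)-3-(hydroxymethyl)-7-methoxy-2,3-dihydrobenzofuran-5-yl]-2-(4-hydroxy-3-methoxyphenyl)propane-1,3-diol | COc1cc([C@H]2Oc3c(OC)cc([C@@H](O)[C@@H](CO)c4ccc(O)c(OC)c4)cc3[C@@H]2CO)ccc1O | target

## Step count and risk

Total steps: 5. Longest linear sequence: 4 (steps 1, 2, 4, 5).

**Step 4 (most likely to fail).** The risks are feruloyl homodimerisation, 8–O–4 instead of 8–5 cross-coupling, ipso attack at C1 of 9 with loss of the side chain, and over-oxidation of the product phenol. The sense of sultam induction is inferred from the thermal-addition model, not taken from a result on this substrate. Fallback, setting out from 14 (with 4) and returning at 17: homodimerise 14 with Ag2O in CH2Cl2 to the bis-sultam 8–5 dehydrodimer F1. Cap its phenol with PivCl/Et3N/DMAP to give the pivalate F2. Ozonise the enoyl C=C (O3, CH2Cl2/MeOH, −78 °C; Me2S) to the 5-formyl coumaran F3. Add boron enolate 7 (from 4, as in step 2) to F3 to give the syn-aldol adduct F4. LiBH4 as in step 5 then converts F4 into 17.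

**Step 2.** The risks are a sluggish reaction between the conjugated arylacetyl enolate and an electron-rich aldehyde, loss of the transient silyl group, and retro-aldol of the phenolic adduct. Fallback, setting out from 4 and 5 and returning at 9: acetylate 5 (Ac2O, pyridine) to vanillin acetate F5. Add the chlorotitanium enolate of 4 (TiCl4, iPr2NEt, NMP, CH2Cl2, −78 → 0 °C) to F5 to give the O-acetyl syn-aldol adduct F6. Remove the aryl acetate with pyrrolidine (CH2Cl2, 0 °C) to give 9.

**Step 5.** The risks are incomplete reduction of the hindered N-acyl sultam, base-induced opening of the coumaran by β-elimination at C3, and retro-aldol of the β-hydroxy imide. Fallback, setting out from 16 and returning at 17: hydrolyse both auxiliaries and the pivalate with LiOH/H2O2 (THF/H2O, 0 °C; Na2SO3 work-up) to the diacid F7. Reduce both carboxylic acids with BH3·SMe2 (THF, 0 °C → rt) to give 17.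

## Further compounds

F1 | step 4 | bis-sultam 8–5 dehydrodimer of 14 (trans-coumaran, free phenol) | COc1cc([C@H]2Oc3c(OC)cc(/C=C/C(=O)N4[C@H]5C[C@@H]6CC[C@@]5(CS4(=O)=O)C6(C)C)cc3[C@@H]2C(=O)N2[C@H]3C[C@@H]4CC[C@@]3(CS2(=O)=O)C4(C)C)ccc1O
F2 | step 4 | aryl pivalate of F1 | COc1cc([C@H]2Oc3c(OC)cc(/C=C/C(=O)N4[C@H]5C[C@@H]6CC[C@@]5(CS4(=O)=O)C6(C)C)cc3[C@@H]2C(=O)N2[C@H]3C[C@@H]4CC[C@@]3(CS2(=O)=O)C4(C)C)ccc1OC(=O)C(C)(C)C
F3 | step 4 | 5-formyl coumaran sultam imide, aryl pivalate | COc1cc([C@H]2Oc3c(OC)cc(C=O)cc3[C@@H]2C(=O)N2[C@H]3C[C@@H]4CC[C@@]3(CS2(=O)=O)C4(C)C)ccc1OC(=O)C(C)(C)C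
F4 | step 4 | O-pivaloyl derivative of 16 (ring-C phenol capped) | COc1cc([C@H]2Oc3c(OC)cc([C@@H](O)[C@@H](C(=O)N4[C@@H](Cc5ccccc5)COC4=O)c4ccc(OC(=O)C(C)(C)C)c(OC)c4)cc3[C@@H]2C(=O)N2[C@H]3C[C@@H]4CC[C@@]3(CS2(=O)=O)C4(C)C)ccc1OC(=O)C(C)(C)C
F5 | step 2 | vanillin acetate | COc1cc(C=O)ccc1OC(C)=O
F6 | step 2 | O-acetyl derivative of 9 | COc1cc([C@@H](O)[C@@H](C(=O)N2[C@@H](Cc3ccccc3)COC2=O)c2ccc(OC(=O)C(C)(C)C)c(OC)c2)ccc1OC(C)=O
F7 | step 5 | coumaran-3-carboxylic acid with 2-aryl-3-hydroxypropanoic acid side chain (diacid, free phenols) | COc1cc([C@H]2Oc3c(OC)cc([C@@H](O)[C@@H](C(=O)O)c4ccc(O)c(OC)c4)cc3[C@@H]2C(=O)O)ccc1O
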